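Everything rests on disconnecting ring A across its C2–C3 and C4–C5 bonds (with C5–C6 opened and re-closed), which reduces that arene to a 3-alkylcyclobut-2-enone and methoxyacetylene. The feature exploited is the 1,3,5-pattern of ring A: methoxyl on C3 and free hydroxyl on C5 lie meta to each other and to the chain on C1. A thermal cyclobutenone–alkoxyalkyne benzannulation builds this ring in one operation with the two oxygens already differentiated, so no resorcinol has to be monomethylated. The precursor is a cyclobutenone whose C3 carries the complete fourteen-carbon tether ending in ring B as its bis(benzyl ether); a single hydrogenolysis finishes the synthesis.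

Key step: step 6

Remark: ring A is numbered C1 (chain carbon), C3 (OMe carbon) and C5 (OH carbon); the target has no stereocentre; compounds 1, 2, 5, 7 and 11 are taken as catalogue chemicals.

Step 1
Reactants: 1 1,3-bis(benzyloxy)-5-bromobenzene; 2 1,14-dibromotetradecane (3 equiv)
Product: 4 1,3-bis(benzyloxy)-5-(14-bromotetradecyl)benzene, via arylmagnesium bromide 3 (not isolated)
Conditions: Mg (I2-activated), THF, reflux; then slow addition to 2, Li2CuCl4 (5 mol %), THF, 0 °C → rt
Reagents that add atoms: none
Why: Copper-catalysed Kumada-type cross-coupling of an aryl Grignard reagent with a primary alkyl bromide should join ring B to the chain, and the excess of 2 with inverse addition should keep a second substitution low (unreacted 2 is recovered by chromatography).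

Step 2
Reactants: 4 1,3-bis(benzyloxy)-5-(14-bromotetradecyl)benzene; 5 lithium acetylide–ethylenediamine complex
Product: 6 1,3-bis(benzyloxy)-5-(hexadec-15-yn-1-yl)benzene
Conditions: 5 (2 equiv), DMSO/THF, 0 °C → rt
Reagents that add atoms: none
Why: SN2 alkylation of the acetylide at an unhindered primary bromide in a dipolar aprotic medium should give the terminal alkyne while the aryl benzyl ethers stay untouched.

Step 3
Reactants: 6 1,3-bis(benzyloxy)-5-(hexadec-15-yn-1-yl)benzene; 7 trichloroacetyl chloride
Product: 9 3-{14-[3,5-bis(benzyloxy)phenyl]tetradecyl}-4,4-dichlorocyclobut-2-en-1-one, via dichloroketene 8 (not isolated)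
Conditions: 7 (2 equiv, slow addition), Zn(Cu) couple, Et2O/DME, rt
Reagents that add atoms: none
Why: Zinc removes two chlorines from 7 to give dichloroketene, whose [2+2] cycloaddition with a terminal alkyne joins the ketene carbonyl carbon to the terminal alkyne carbon so that the chain sits on C3 of the cyclobutenone, and DME should bind the ZnCl2 formed and so spare the benzyl ethers and ring B.

Step 4
Reactants: 9 3-{14-[3,5-bis(benzyloxy)phenyl]tetradecyl}-4,4-dichlorocyclobut-2-en-1-one
Product: 10 3-{14-[3,5-bis(benzyloxy)phenyl]tetradecyl}cyclobut-2-en-1-one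
Conditions: Zn dust, AcOH, TMEDA, EtOH, 0 °C → rt
Reagents that add atoms: none
Why: Reductive dehalogenation of the two C–Cl bonds next to the carbonyl through zinc enolates, buffered by TMEDA and AcOH to avoid opening of the strained enone, should give the 3-alkylcyclobutenone (any isomer formed by chlorine migration in step 3 is expected to converge on the same ketone).

Step 5
Reactants: 11 2-chloro-1,1-dimethoxyethane (chloroacetaldehyde dimethyl acetal)
Product: 13 methoxyacetylene, via sodium methoxyacetylide 12 (not isolated)
Conditions: NaNH2 (3 equiv), liq. NH3, −33 °C; evaporate NH3; cold sat. aq NaCl; distil into toluene at −78 °C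
Reagents that add atoms: none
Why: Twofold base-induced elimination (methanol, then HCl) of the chloroacetal gives the alkynyl ether, which the third equivalent of amide holds as its sodium salt until the aqueous quench, the classical preparation of 1-alkoxyalkynes.

Step 6
Reactants: 10 3-{14-[3,5-bis(benzyloxy)phenyl]tetradecyl}cyclobut-2-en-1-one; 13 methoxyacetylene
Product: 18 3-{14-[3,5-bis(benzyloxy)phenyl]tetradecyl}-5-methoxyphenol, via vinylketene 14 (not isolated), via 4-vinylcyclobutenone 15 (not isolated), via dienylketene 16 (not isolated), via cyclohexa-2,4-dienone 17 (not isolated)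
Conditions: 13 (3 equiv), toluene, 80 °C, sealed tube
Reagents that add atoms: none
Why: Heat converts 10 by conrotatory four-electron ring opening (cleaving the future C5–C6 bond) into vinylketene 14, whose ketene unit combines with alkyne 13 in a [2+2] cycloaddition to give 15, creating C4–C5 and C2–C3; a second four-electron opening of 15 produces dienylketene 16, and its disrotatory six-electron ring closure re-forms C5–C6, after which dienone 17 enolises to phenol 18. The closest known reaction type is the Danheiser benzannulation of 3-alkylcyclobutenones with alkoxyacetylenes, which delivers resorcinol monoalkyl ethers. Ring A is therefore closed by a 6π electrocyclisation of a ketene-terminated triene, preceded by a transient four-membered ring that is closed by ketene–alkyne [2+2] cycloaddition and opened again. No stereocentre remains, because the single sp3 ring carbon of racemic 15 becomes C2 of the arene. The selectivity required is the orientation of the [2+2] event, and the polarisation of 13 dictates it: the unsubstituted, nucleophilic alkyne carbon attacks the electrophilic ketene carbon, so the methoxy-bearing carbon becomes C3 and the ketene carbon becomes the hydroxyl carbon C5. The saturated tether and the aryl benzyl ethers of ring B are thermally inert at 80 °C, and the excess of 13 should outrun ketene dimerisation and acylation of the phenol formed.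

Step 7
Reactants: 18 3-{14-[3,5-bis(benzyloxy)phenyl]tetradecyl}-5-methoxyphenol
Product: 19 5-[14-(3-hydroxy-5-methoxyphenyl)tetradecyl]benzene-1,3-diol
Conditions: H2 (1 atm), 10% Pd/C, EtOAc/MeOH, rt
Reagents that add atoms: none
Why: Catalytic hydrogenolysis of the two aryl benzyl ethers should release the resorcinol of ring B, while the aryl methyl ether, the free phenol and the saturated chain are inert.

Compound list
1 | 1,3-bis(benzyloxy)-5-bromobenzene | Brc1cc(OCc2ccccc2)cc(OCc2ccccc2)c1 | starting material
2 | 1,14-dibromotetradecane | BrCCCCCCCCCCCCCCBr | starting material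
3 | [3,5-bis(benzyloxy)phenyl]magnesium bromide | Br[Mg]c1cc(OCc2ccccc2)cc(OCc2ccccc2)c1 | intermediate
4 | 1,3-bis(benzyloxy)-5-(14-bromotetradecyl)benzene | BrCCCCCCCCCCCCCCc1cc(OCc2ccccc2)cc(OCc2ccccc2)c1 | intermediate
5 | lithium acetylide–ethylenediamine complex | [Li+].[C-]#C.NCCN | starting material
6 | 1,3-bis(benzyloxy)-5-(hexadec-15-yn-1-yl)benzene | C#CCCCCCCCCCCCCCCc1cc(OCc2ccccc2)cc(OCc2ccccc2)c1 | intermediate
7 | trichloroacetyl chloride | O=C(Cl)C(Cl)(Cl)Cl | starting material
8 | dichloroketene | O=C=C(Cl)Cl | intermediate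
9 | 3-{14-[3,5-bis(benzyloxy)phenyl]tetradecyl}-4,4-dichlorocyclobut-2-en-1-one | O=C1C=C(CCCCCCCCCCCCCCc2cc(OCc3ccccc3)cc(OCc3ccccc3)c2)C1(Cl)Cl | intermediate
10 | 3-{14-[3,5-bis(benzyloxy)phenyl]tetradecyl}cyclobut-2-en-1-one | O=C1C=C(CCCCCCCCCCCCCCc2cc(OCc3ccccc3)cc(OCc3ccccc3)c2)C1 | intermediate
11 | 2-chloro-1,1-dimethoxyethane | COC(CCl)OC | starting material
12 | sodium methoxyacetylide | [Na+].[C-]#COC | intermediate
13 | methoxyacetylene | COC#C | intermediate
14 | 3-{14-[3,5-bis(benzyloxy)phenyl]tetradecyl}buta-1,3-dien-1-one (vinylketene) | O=C=CC(=C)CCCCCCCCCCCCCCc1cc(OCc2ccccc2)cc(OCc2ccccc2)c1 | intermediate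
15 | 4-{16-[3,5-bis(benzyloxy)phenyl]hexadec-1-en-2-yl}-3-methoxycyclobut-2-en-1-one (racemic) | O=C1C=C(OC)C1C(=C)CCCCCCCCCCCCCCc2cc(OCc3ccccc3)cc(OCc3ccccc3)c2 | intermediate
16 | (3E)-5-{14-[3,5-bis(benzyloxy)phenyl]tetradecyl}-3-methoxyhexa-1,3,5-trien-1-one (dienylketene) | O=C=C/C(OC)=C\C(=C)CCCCCCCCCCCCCCc1cc(OCc2ccccc2)cc(OCc2ccccc2)c1 | intermediate
17 | 5-{14-[3,5-bis(benzyloxy)phenyl]tetradecyl}-3-methoxycyclohexa-2,4-dien-1-one | O=C1C=C(OC)C=C(CCCCCCCCCCCCCCc2cc(OCc3ccccc3)cc(OCc3ccccc3)c2)C1 | intermediate
18 | 3-{14-[3,5-bis(benzyloxy)phenyl]tetradecyl}-5-methoxyphenol | COc1cc(O)cc(CCCCCCCCCCCCCCc2cc(OCc3ccccc3)cc(OCc3ccccc3)c2)c1 | intermediate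
19 | 5-[14-(3-hydroxy-5-methoxyphenyl)tetradecyl]benzene-1,3-diol | COc1cc(O)cc(CCCCCCCCCCCCCCc2cc(O)cc(O)c2)c1 | target

Total step count: 7. Longest linear sequence: 6 steps (1, 2, 3, 4, 6, 7); step 5 is a one-step side branch.

Steps most likely to fail

Step 6. The vinylketene may be consumed by dimerisation or by acylating the phenol as it forms, and the volatile alkyne may leave the solution before the cycloaddition. The fallback gives up the annulation and brings ring A in preformed; it sets out from bromide 4. Purchased 3-bromo-5-methoxyphenol (COc1cc(O)cc(Br)c1) is benzylated (BnBr, K2CO3, DMF) to 1-(benzyloxy)-3-bromo-5-methoxybenzene F1, which Mg in THF converts into [3-(benzyloxy)-5-methoxyphenyl]magnesium bromide F2. Copper-catalysed coupling (Li2CuCl4, THF) of this reagent with 4 should give 1,3-bis(benzyloxy)-5-{14-[3-(benzyloxy)-5-methoxyphenyl]tetradecyl}benzene F3, and hydrogenolysis over Pd/C removes all three benzyl groups, so the fallback comes back to the route at target 19.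

Step 3. The ZnCl2 formed with the ketene may attack the benzyl ethers or promote acylation of electron-rich ring B, and ketene oligomerisation may outpace addition to the unactivated alkyne. The fallback avoids ketene chemistry and sets out from bromide 4, replacing steps 2 to 4. Mg in THF converts 4 into {14-[3,5-bis(benzyloxy)phenyl]tetradecyl}magnesium bromide F4, which is added at −78 °C to the carbonyl of purchased 3-ethoxycyclobut-2-en-1-one (CCOC1=CC(=O)C1). Protonation gives 1-{14-[3,5-bis(benzyloxy)phenyl]tetradecyl}-3-ethoxycyclobut-2-en-1-ol F5, which is not isolated: dilute HCl should effect hydrolysis of the enol ether with allylic transposition (Stork–Danheiser-type), and the fallback comes back to the route at cyclobutenone 10.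

Step 1. Transfer of the aryl group from magnesium through copper to the alkyl bromide may be slow, which leaves room for biaryl homocoupling and for a second substitution on the dibromide. The fallback makes the aryl–chain bond by acyl substitution and sets out from aryl bromide 1, replacing steps 1 and 2. Bromine–lithium exchange (n-BuLi, THF, −78 °C) gives [3,5-bis(benzyloxy)phenyl]lithium F6, which opens purchased pentadecanolide (O=C1CCCCCCCCCCCCCCO1) to 1-[3,5-bis(benzyloxy)phenyl]-15-hydroxypentadecan-1-one F7. Wolff–Kishner reduction (N2H4·H2O, KOH, diethylene glycol, 200 °C) should give 15-[3,5-bis(benzyloxy)phenyl]pentadecan-1-ol F8, and Dess–Martin oxidation gives 15-[3,5-bis(benzyloxy)phenyl]pentadecanal F9. Ohira–Bestmann homologation (dimethyl (1-diazo-2-oxopropyl)phosphonate, K2CO3, MeOH/THF) then comes back to the route at alkyne 6.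

Further compounds
F1 | step 6 | 1-(benzyloxy)-3-bromo-5-methoxybenzene | COc1cc(Br)cc(OCc2ccccc2)c1
F2 | step 6 | [3-(benzyloxy)-5-methoxyphenyl]magnesium bromide | COc1cc([Mg]Br)cc(OCc2ccccc2)c1
F3 | step 6 | 1,3-bis(benzyloxy)-5-{14-[3-(benzyloxy)-5-methoxyphenyl]tetradecyl}benzene | COc1cc(OCc2ccccc2)cc(CCCCCCCCCCCCCCc2cc(OCc3ccccc3)cc(OCc3ccccc3)c2)c1
F4 | step 3 | {14-[3,5-bis(benzyloxy)phenyl]tetradecyl}magnesium bromide | Br[Mg]CCCCCCCCCCCCCCc1cc(OCc2ccccc2)cc(OCc2ccccc2)c1
F5 | step 3 | 1-{14-[3,5-bis(benzyloxy)phenyl]tetradecyl}-3-ethoxycyclobut-2-en-1-ol (racemic) | CCOC1=CC(O)(CCCCCCCCCCCCCCc2cc(OCc3ccccc3)cc(OCc3ccccc3)c2)C1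
F6 | step 1 | [3,5-bis(benzyloxy)phenyl]lithium | [Li]c1cc(OCc2ccccc2)cc(OCc2ccccc2)c1
F7 | step 1 | 1-[3,5-bis(benzyloxy)phenyl]-15-hydroxypentadecan-1-one | O=C(CCCCCCCCCCCCCCO)c1cc(OCc2ccccc2)cc(OCc2ccccc2)c1
F8 | step 1 | 15-[3,5-bis(benzyloxy)phenyl]pentadecan-1-ol | OCCCCCCCCCCCCCCCc1cc(OCc2ccccc2)cc(OCc2ccccc2)c1
F9 | step 1 | 15-[3,5-bis(benzyloxy)phenyl]pentadecanal | O=CCCCCCCCCCCCCCCc1cc(OCc2ccccc2)cc(OCc2ccccc2)c1
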